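In my view the flask is an account of E. I assume that L and X each spend one E, so the E charged equals E left plus D formed plus X consumed. L's side of the account closes: in the last oak reading, D and L sum to 101% of the L charged.

| flask | L | E | X | G | temperature | remark | time |
|---|---|---|---|---|---|---|---|
| birch | 10 mM | 1.5 equiv | 0.70 equiv | 1 mol% | −30 °C | run made earlier |  |
| oak | 10 mM | 1.5 equiv | 4.6 equiv | 1 mol% | −8 °C | run made earlier |  |
| ash | 10 mM | 2.5 equiv | 1 equiv | 1 mol% | −30 °C | run made earlier |  |
| autumn | 10 mM | 6.00 equiv | 0.670 equiv | 1 mol% | 0 °C |  | 20 h |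
| spring | 10 mM | 1.50 equiv | 1.00 equiv | 1 mol% | −40 °C |  | 20 h |
| noon | 10 mM | 1.50 equiv | 1.00 equiv | 1 mol% | 0 °C |  | 20 h |
| winter | 10 mM | 1.50 equiv | 4.00 equiv | 0.6 mol% | 0 °C |  | 20 h |
| midnight | 10 mM | 3.00 equiv | 0.500 equiv | 0.25 mol% | 0 °C |  | 20 h |

| run | time / h | D / % | L / % |
|---|---|---|---|
| birch | 6.00 | 8 | 94 |
| birch | 12.0 | 10 | 88 |
| birch | 20.0 | 18 | 85 |
| birch | 25.0 | 19 | 76 |
| birch | 40.0 | 26 | 75 |
| oak | 0.833 | 4 | 96 |
| oak | 1.33 | 4 | 95 |
| oak | 2.00 | 5 | 93 |
| oak | 3.00 | 11 | 91 |
| oak | 4.00 | 11 | 92 |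
| oak | 6.00 | 14 | 90 |
| oak | 10.0 | 13 | 88 |
| ash | 8.00 | 12 | 86 |
| ash | 20.0 | 28 | 76 |
| ash | 25.0 | 30 | 71 |
| ash | 40.0 | 39 | 61 |

(each reading ± 1.5 percentage points)

- no earlier run changes the charge of G; that part of a forecast is a guess

* the flasks by amount of D, in percent of the L charged, highest first, at 20 h (autumn / spring / noon / winter / midnight)
* the amount of D, in percent of the L charged of the flask you put first, at 20 h
* the amount of D, in percent of the L charged of the flask you put last, at 20 h

If L and X compete for E, with D formed at a[L][E] and X lost at s·a[X][E], I describe the split by one ratio: s, the rate of X against that of L per unit concentration, the selectivity factor. I read it in two ways.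

The first way assumes that oak stalls because E is spent. Its last two D readings average 13.5%, and competition gives

s = ln([X]₀/[X]end) / ln([L]₀/[L]end) = 2.43

The second way uses the slowing of birch, at another temperature. Averaging D with the L consumed gives progress of 16.5% at 20.0 h and 25.5% at 40.0 h. That reads as a slowing constant of 0.0303 /h and a starting a[E] of 0.0110 /h. The rate a[L][E] should slow at a([L] + [E] + s[X]), so

s = 2.33

The two readings agree within their scatter, so I carry their mean, 2.38.

For winter, if E is spent by the asked time, D is about [E]₀[L]₀/([L]₀ + s[X]₀), which is 14.3%; the loading of G is a guess here. In autumn, L and X together can take 1.67 equiv of the 6.00 equiv charged, so I put that flask first.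

The forecast reads differently: “The runs fit a catalyst that dies while it works”. It gives autumn > noon > spring > winter > midnight, with 32% on top and 4.5% at the bottom. Its winter is 5.5%, against my 14.3%.

The flasks give autumn > midnight > noon > winter > spring, with 94.9% and 8.03%.

    L + E + G ⇌ G + D (K = 510 /M, k = 59000 /M²/h, Ea = 39.0 kJ/mol, ΔH = 2.00 kJ/mol)
    X + E + G → G + Z (k = 1.30 × 10⁵ /M²/h, Ea = 38.0 kJ/mol)
    G → J (k = 0.0180 /h, Ea = 97.0 kJ/mol)
    (constants at 0 °C)

Winter stalls as the account says: at 20.0 h, E stands at 1.55% of its charge and D at 15.2%, beside my 14.3%. Its L and X left give a ratio of 2.43, beside s of 2.38. Midnight, with 72.5% of its E left, gives 2.27 on 45.1% of D. Autumn keeps 73% of its E, and the reverse step accounts for 78% of what is missing from its D: without that step, its D stands at 98.9% rather than 94.9%.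

The runs stem from a simulated flask for substances that don't exist, and the scatter is random.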